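**Retrosynthetic overview**
1. 13 ⇒ two molecules of hydroxy-pyranone 10 + C4 bis-ylide 12: one double Wittig makes both exocyclic (Z)-alkenes in the last step.
2. 10 ⇒ hydroxy-lactone 8: one-carbon ring expansion of the bought lactone ring to the pyranone (proposed carbenoid insertion), after the cyclopentane is in place.
3. 8 ⇒ aldehyde 7: intramolecular carbonyl-ene closes the cyclopentane and sets C1 and C5 from C4.
4. 7 ⇒ diene 5 ⇒ ketone 4: methylenation, then allylic-strain-controlled hydroboration sets C4 from the bought lactone centre.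
5. 4 ⇒ (R)-lactone acid 1 + homoprenyl bromide 2: nickel-catalysed electroreductive acyl–alkyl coupling forms the fragment-joining C–C bond at the cathode. Ring order: lactone (bought) → cyclopentane → pyranone → dimer.

Assumption: 1 (the deamination product of D-glutamic acid), 2 and 11 are bought; stereochemical outcomes are predicted by analogy and have not been tested.
Labels: cyclopentane C1 (isopropenyl) to C5 (carbinol), C4 carries the pyran; pyran O, C2′ (stereocentre) to C6′ (OCH2), C5′ = alkylidene carbon.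

**Step 1**
Reactants: 1 (2R)-5-oxotetrahydrofuran-2-carboxylic acid; 2 5-bromo-2-methylpent-2-ene
Product: 4 (5R)-5-(5-methylhex-4-enoyl)dihydrofuran-2(3H)-one, via acid chloride 3 (not isolated)
Conditions: (COCl)2, cat. DMF, CH2Cl2, 0 °C to rt, concentrate; then 2 (1.5 equiv), NiBr2(dme) (10 mol%), 4,4′-di-tert-butyl-2,2′-bipyridine (12 mol%), NaI (0.3 equiv), DMA, undivided cell, Zn anode, Ni-foam cathode, constant current, 2.2 F/mol, rt
Reagents that add atoms: none
Why: Nickel-catalysed electroreductive cross-electrophile acylation (Weix-type acyl chloride/alkyl halide coupling run at a cathode): the acyl chloride adds to zerovalent nickel, the homoprenyl radical released from 2 by monovalent nickel is captured and reductive elimination gives the ketone, with no base or organometallic present, so the lactone and the bought C2′ centre are untouched.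

**Step 2**
Reactants: 4 (5R)-5-(5-methylhex-4-enoyl)dihydrofuran-2(3H)-one
Product: 5 (5R)-5-(6-methylhepta-1,5-dien-2-yl)dihydrofuran-2(3H)-one
Conditions: Zn, CH2Br2, TiCl4, THF/CH2Cl2, 0 °C to rt
Reagents that add atoms: dibromomethane, BrCBr
Why: Lombardo–Takai methylenation: the non-basic CH2(ZnBr)2/TiCl4 reagent converts the ketone, but not the lactone, into the 1,1-disubstituted alkene without enolising the adjacent C2′ centre.

**Step 3**
Reactants: 5 (5R)-5-(6-methylhepta-1,5-dien-2-yl)dihydrofuran-2(3H)-one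
Product: 6 (5R)-5-[(2S)-1-hydroxy-6-methylhept-5-en-2-yl]dihydrofuran-2(3H)-one
Conditions: 9-BBN (1.5 equiv), THF, 0 °C to rt; then 30% H2O2, aq. NaOAc, 0 °C; minor diastereomer removed by chromatography
Reagents that add atoms: hydrogen peroxide, OO
Why: Allylic-strain-controlled (Still–Barrish-type) hydroboration–oxidation: 9-BBN reacts only at the 1,1-disubstituted alkene (far faster than at the trisubstituted one) and adds anti to the ring CH2 of the allylic centre with its C–H inside, giving the 2,3-anti product and so setting C4 from the bought centre.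

**Step 4**
Reactants: 6 (5R)-5-[(2S)-1-hydroxy-6-methylhept-5-en-2-yl]dihydrofuran-2(3H)-one
Product: 7 (2R)-6-methyl-2-[(2R)-5-oxotetrahydrofuran-2-yl]hept-5-enal
Conditions: TEMPO (10 mol%), PhI(OAc)2 (1.1 equiv), CH2Cl2, rt; crude aldehyde used at once
Reagents that add atoms: none
Why: Oxoammonium (TEMPO/PhI(OAc)2) oxidation stops at the aldehyde under base-free conditions, so C4 is not epimerised and the β-acyloxy aldehyde does not eliminate.

**Step 5**
Reactants: 7 (2R)-6-methyl-2-[(2R)-5-oxotetrahydrofuran-2-yl]hept-5-enal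
Product: 8 (5R)-5-[(1S,2S,3R)-2-hydroxy-3-(prop-1-en-2-yl)cyclopentyl]dihydrofuran-2(3H)-one
Conditions: Me2AlCl (2.2 equiv), CH2Cl2, −78 to −30 °C; 1 M HCl quench
Reagents that add atoms: none
Why: Intramolecular Lewis-acid carbonyl-ene reaction (Snider-type Me2AlCl conditions): the concerted bicyclic transition state holds the carbonyl oxygen syn to the hydrogen-donating isopropylidene (OH cis to isopropenyl) with the lactonyl group pseudo-equatorial (trans to OH), so C5 and C1 are both set by C4.

**Step 6**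
Reactants: 8 (5R)-5-[(1S,2S,3R)-2-hydroxy-3-(prop-1-en-2-yl)cyclopentyl]dihydrofuran-2(3H)-one
Product: 10 (6R)-6-[(1S,2S,3R)-2-hydroxy-3-(prop-1-en-2-yl)cyclopentyl]dihydro-2H-pyran-3(4H)-one, via iodomethyl ketone 9 (not isolated)
Conditions: CH2I2 (2.5 equiv), MeLi·LiBr (3.0 equiv, slow addition), THF/Et2O, −78 °C; then warm to 0 °C; H2O
Reagents that add atoms: diiodomethane, ICI
Why: Proposed new method: one-flask carbenoid ring expansion of a γ-lactone to a dihydropyran-3-one, in which LiCH2I (made in situ by I/Li exchange, faster than MeLi addition; the first MeLi equivalent only deprotonates the hydroxyl) adds once to the lactone carbonyl to give a lithium hemiketalate stable at −78 °C, and on warming (after excess carbenoid has decomposed) the ring-opened δ-alkoxide displaces iodide from the α-iodomethyl ketone 9 by 6-exo-tet attack (or via the spiro epoxy-ether and a 1,2-oxygen shift) to form the O–CH2 bond; the closest known chemistry is the halomethyllithium homologation of esters to α-halomethyl ketones and the base-induced cyclisation of hydroxy α-halo ketones, and no stereocentre is involved.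

**Step 7**
Reactants: 10 (6R)-6-[(1S,2S,3R)-2-hydroxy-3-(prop-1-en-2-yl)cyclopentyl]dihydro-2H-pyran-3(4H)-one (2.2 equiv); 11 butane-1,4-diylbis(triphenylphosphonium) dibromide
Product: 13 testudinariol A, via bis-ylide 12 (not isolated)
Conditions: 11, KN(SiMe3)2 (2.0 equiv), THF, 0 °C; then 10, THF/HMPA, −78 °C to rt
Reagents that add atoms: none
Why: Double Wittig olefination: non-stabilised ylides add to α-alkoxy ketones under salt-free conditions with the ylide chain ending cis to the oxygen-bearing CH2 (Still's Z-selective α-alkoxy-ketone Wittig), which is the geometry of both exocyclic alkenes; proton exchange between the free hydroxyl and the ylide is reversible and no stereocentre is α to the carbonyl.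

**Compound list**
1 | (2R)-5-oxotetrahydrofuran-2-carboxylic acid | OC(=O)[C@H]1CCC(=O)O1 | starting material
2 | 5-bromo-2-methylpent-2-ene (homoprenyl bromide) | CC(C)=CCCBr | starting material
3 | (2R)-5-oxotetrahydrofuran-2-carbonyl chloride | O=C(Cl)[C@H]1CCC(=O)O1 | intermediate
4 | (5R)-5-(5-methylhex-4-enoyl)dihydrofuran-2(3H)-one | CC(C)=CCCC(=O)[C@H]1CCC(=O)O1 | intermediate
5 | (5R)-5-(6-methylhepta-1,5-dien-2-yl)dihydrofuran-2(3H)-one | C=C(CCC=C(C)C)[C@H]1CCC(=O)O1 | intermediate
6 | (5R)-5-[(2S)-1-hydroxy-6-methylhept-5-en-2-yl]dihydrofuran-2(3H)-one | CC(C)=CCC[C@H]([C@H]1CCC(=O)O1)CO | intermediate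
7 | (2R)-6-methyl-2-[(2R)-5-oxotetrahydrofuran-2-yl]hept-5-enal | CC(C)=CCC[C@H]([C@H]1CCC(=O)O1)C=O | intermediate
8 | (5R)-5-[(1S,2S,3R)-2-hydroxy-3-(prop-1-en-2-yl)cyclopentyl]dihydrofuran-2(3H)-one | C=C(C)[C@H]1CC[C@H]([C@H]2CCC(=O)O2)[C@H]1O | intermediate
9 | (5R)-5-hydroxy-5-[(1R,2S,3R)-2-hydroxy-3-(prop-1-en-2-yl)cyclopentyl]-1-iodopentan-2-one | C=C(C)[C@H]1CC[C@H]([C@H](O)CCC(=O)CI)[C@H]1O | intermediate
10 | (6R)-6-[(1S,2S,3R)-2-hydroxy-3-(prop-1-en-2-yl)cyclopentyl]dihydro-2H-pyran-3(4H)-one | C=C(C)[C@H]1CC[C@H]([C@H]2CCC(=O)CO2)[C@H]1O | intermediate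
11 | butane-1,4-diylbis(triphenylphosphonium) dibromide | [Br-].[Br-].c1ccc(cc1)[P+](CCCC[P+](c1ccccc1)(c1ccccc1)c1ccccc1)(c1ccccc1)c1ccccc1 | starting material
12 | (butane-1,4-diylidene)bis(triphenyl-λ5-phosphane), the bis-ylide | C(CCC=P(c1ccccc1)(c1ccccc1)c1ccccc1)=P(c1ccccc1)(c1ccccc1)c1ccccc1 | intermediate
13 | testudinariol A: two (1S,2R,5S)-2-(prop-1-en-2-yl)cyclopentan-1-ol units, each bearing at C5 a (2R)-tetrahydro-2H-pyran-2-yl ring, the two pyran C5 atoms joined as a (Z,Z) C5=CH–CH2–CH2–CH=C5 diene (chain cis to each ring OCH2) | C=C(C)[C@H]1CC[C@H]([C@H]2CC/C(=C/CC/C=C3/CC[C@H]([C@H]4CC[C@H](C(=C)C)[C@@H]4O)OC3)CO2)[C@H]1O | target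

**Totals**
Total step count: 7. Longest linear sequence: 7 steps (1 → 13); 2 and 11 are used as bought.

**Steps most likely to fail, with fallbacks**

Step 6 (proposed new ring expansion). The carbenoid may add twice, MeLi may add directly, or the hemiketalate may fail to open and cyclise cleanly. The fallback uses known sulfoxonium-ylide chemistry and sets out from 8. Dimethylsulfoxonium methylide (Me3S(O)I, KOtBu, THF, 60 °C) opens the lactone to (5R)-1-[dimethyl(oxo)-λ6-sulfanylidene]-5-hydroxy-5-[(1R,2S,3R)-2-hydroxy-3-(prop-1-en-2-yl)cyclopentyl]pentan-2-one F3. Intramolecular carbenoid O–H insertion with [Ir(cod)Cl]2 (2 mol%, toluene, 80 °C) then closes the six-membered ring through the nearer hydroxyl and comes back to the route at 10.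

Step 3 (diastereoselectivity of the hydroboration). The anti preference is established for free allylic alcohols and ethers, and the acyloxy-type ring oxygen of 5 may give a lower ratio. The fallback sets out from 5 and first reveals the free alcohol. Pyrrolidine (neat, 40 °C) opens the lactone to (4R)-4-hydroxy-9-methyl-5-methylidene-1-(pyrrolidin-1-yl)dec-8-en-1-one F1. 9-BBN followed by H2O2/NaOH on this free secondary allylic alcohol gives (4R,5S)-4-hydroxy-5-(hydroxymethyl)-9-methyl-1-(pyrrolidin-1-yl)dec-8-en-1-one F2. p-TsOH in toluene at 60 °C relactonises F2 and comes back to the route at 6.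

Step 7 (double Wittig). The bis-ylide may give mono-olefination or side reactions, and two olefinations must both be Z-selective in one flask. The fallback builds the diene one alkene at a time and sets out from 10.
- Wittig reaction of 10 with the ylide from [4-(tert-butyldimethylsilyloxy)butyl]triphenylphosphonium bromide and KN(SiMe3)2 gives (1S,2R,5S)-5-[(2R,5Z)-5-(4-{[tert-butyl(dimethyl)silyl]oxy}butylidene)tetrahydro-2H-pyran-2-yl]-2-(prop-1-en-2-yl)cyclopentan-1-ol F4.
- TBAF gives (1S,2R,5S)-5-[(2R,5Z)-5-(4-hydroxybutylidene)tetrahydro-2H-pyran-2-yl]-2-(prop-1-en-2-yl)cyclopentan-1-ol F5.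
- I2, PPh3 and imidazole convert the primary hydroxyl selectively to (1S,2R,5S)-5-[(2R,5Z)-5-(4-iodobutylidene)tetrahydro-2H-pyran-2-yl]-2-(prop-1-en-2-yl)cyclopentan-1-ol F6.
- PPh3 in MeCN at 80 °C gives [(4Z)-4-{(6R)-6-[(1S,2S,3R)-2-hydroxy-3-(prop-1-en-2-yl)cyclopentyl]tetrahydro-2H-pyran-3-ylidene}butyl]triphenylphosphonium iodide F7.
- KN(SiMe3)2 and a second equivalent of 10 (THF/HMPA, −78 °C to rt) then come back to the route at 13.

**Further compounds**
F1 | step 3 | (4R)-4-hydroxy-9-methyl-5-methylidene-1-(pyrrolidin-1-yl)dec-8-en-1-one | C=C(CCC=C(C)C)[C@H](O)CCC(=O)N1CCCC1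
F2 | step 3 | (4R,5S)-4-hydroxy-5-(hydroxymethyl)-9-methyl-1-(pyrrolidin-1-yl)dec-8-en-1-one | CC(C)=CCC[C@@H](CO)[C@H](O)CCC(=O)N1CCCC1
F3 | step 6 | (5R)-1-[dimethyl(oxo)-λ6-sulfanylidene]-5-hydroxy-5-[(1R,2S,3R)-2-hydroxy-3-(prop-1-en-2-yl)cyclopentyl]pentan-2-one | C=C(C)[C@H]1CC[C@H]([C@H](O)CCC(=O)C=S(C)(C)=O)[C@H]1O
F4 | step 7 | (1S,2R,5S)-5-[(2R,5Z)-5-(4-{[tert-butyl(dimethyl)silyl]oxy}butylidene)tetrahydro-2H-pyran-2-yl]-2-(prop-1-en-2-yl)cyclopentan-1-ol | C=C(C)[C@H]1CC[C@H]([C@H]2CC/C(=C/CCCO[Si](C)(C)C(C)(C)C)CO2)[C@H]1O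
F5 | step 7 | (1S,2R,5S)-5-[(2R,5Z)-5-(4-hydroxybutylidene)tetrahydro-2H-pyran-2-yl]-2-(prop-1-en-2-yl)cyclopentan-1-ol | C=C(C)[C@H]1CC[C@H]([C@H]2CC/C(=C/CCCO)CO2)[C@H]1O
F6 | step 7 | (1S,2R,5S)-5-[(2R,5Z)-5-(4-iodobutylidene)tetrahydro-2H-pyran-2-yl]-2-(prop-1-en-2-yl)cyclopentan-1-ol | C=C(C)[C@H]1CC[C@H]([C@H]2CC/C(=C/CCCI)CO2)[C@H]1O
F7 | step 7 | [(4Z)-4-{(6R)-6-[(1S,2S,3R)-2-hydroxy-3-(prop-1-en-2-yl)cyclopentyl]tetrahydro-2H-pyran-3-ylidene}butyl]triphenylphosphonium iodide | C=C(C)[C@H]1CC[C@H]([C@H]2CC/C(=C/CCC[P+](c3ccccc3)(c3ccccc3)c3ccccc3)CO2)[C@H]1O.[I-]
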